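**Retrosynthetic overview**

1. The target has ring A, a (3R,6R)-3-hydroxy-ε-type cyclohexene, tied through C7H2–C8H2 to a butenolide (ring C: O–C19(=O)–C9=C10–C11, exocyclic C11=C12, Z), and ring B, a (3′R)-3′-hydroxy-β-type cyclohexene, at the far end of the all-E polyene.
2. The strategy rests on the lactone carbonyl C19 lying between the ring α-carbon C9 and the ring oxygen on C11: ring C is closed by inserting CO between the vinylic carbon–iodine bond at C9 and the enol oxygen of the C11 ketone of a (Z)-β-iodoenone, which also creates C11=C12.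
3. The iodoenone comes from an ynone (hydroiodination), assembled from a ring A butyne (α-ionone, resolved at the 3-hydroxy stage) and a C6 aldehyde made from (E)-3-methylpent-2-en-4-yn-1-ol.
4. The last C=C bond, C15=C15′, is made by a Wittig reaction between the butenolide dienal and a ring B C20 phosphonium salt (ketoisophorone, enol triflate, Stille coupling, Horner–Wadsworth–Emmons extension); desilylation follows.
5. Ring order: rings A and B are carried intact from the starting materials; ring C is the only ring formed, in step 14.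

Key step: step 14

Remark on locants: the ring A half is numbered C1–C15, with C19 the lactone carbonyl carbon; the ring B half carries primes; TBS = tert-butyldimethylsilyl.

Assumption: in step 5 the lipase is taken to acetylate the (3S,6S)-alcohol faster (gem-dimethyl flank as the large group, vinylic flank as the medium group in the usual size model for secondary alcohols), so the (3R,6R)-alcohol is recovered; with the opposite preference the acetate fraction would be methanolysed and carried on.

**Route**

Step 1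
Reactants: 1 (±)-α-ionone
Product: 3 (±)-7,8-dihydro-α-ionone, via triethylsilyl enol ether 2 (not isolated)
Conditions: Et3SiH, RhCl(PPh3)3 (0.5 mol %), 50 °C; then K2CO3, MeOH, rt
Reagents that add atoms: none
Why: Rhodium-catalysed 1,4-hydrosilylation with a monohydrosilane (conjugate reduction) should reduce only the C7=C8 bond of the enone, methanolysis of the silyl enol ether frees the saturated ketone, and the hindered trisubstituted ring alkene is left alone.

Step 2
Reactants: 3 (±)-7,8-dihydro-α-ionone
Product: 4 (±)-dihydro-α-ionone ethylene ketal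
Conditions: HOCH2CH2OH, PPTS (cat.), benzene, reflux (Dean–Stark)
Reagents that add atoms: ethylene glycol, OCCO
Why: Acid-catalysed ketalisation with azeotropic removal of water masks the methyl ketone for the ring oxidation and reduction, and the weak pyridinium acid should not shift the ring double bond.

Step 3
Reactants: 4 (±)-dihydro-α-ionone ethylene ketal
Product: 5 (±)-3-oxo-7,8-dihydro-α-ionone ethylene ketal
Conditions: t-BuOOH (5 equiv), Rh2(cap)4 (cap = caprolactamate, 0.5 mol %), K2CO3, CH2Cl2, rt
Reagents that add atoms: tert-butyl hydroperoxide, CC(C)(C)OO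
Why: Radical allylic C–H oxidation by the tert-butylperoxyl chain should attack the only unhindered allylic methylene, C3, and give the conjugated enone, while the ketal is stable to the basic medium.

Step 4
Reactants: 5 (±)-3-oxo-7,8-dihydro-α-ionone ethylene ketal
Product: 6 (±)-trans-3-hydroxy-7,8-dihydro-α-ionone ethylene ketal
Conditions: K[(s-Bu)3BH], THF, −78 °C; then H2O
Reagents that add atoms: none
Why: 1,2-Reduction of the β,β-disubstituted enone by a bulky trialkylborohydride, in which hydride should enter C3 anti to the axial C1 methyl group of the half-chair that holds the C6 side chain pseudo-axial, so that the new carbinol is set trans to the side chain (3R*,6R*) and any cis epimer is removed by chromatography.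

Step 5
Reactants: 6 (±)-trans-3-hydroxy-7,8-dihydro-α-ionone ethylene ketal
Product: 7 (3R,6R)-3-hydroxy-7,8-dihydro-α-ionone ethylene ketal
Conditions: lipase PS (Burkholderia cepacia), vinyl acetate, t-BuOMe, 30 °C, stopped slightly beyond half conversion; chromatography
Reagents that add atoms: none
Why: Lipase-catalysed kinetic resolution by enantioselective acetylation should consume the (3S,6S)-alcohol and leave the (3R,6R)-alcohol, so the enzyme fixes the absolute configuration of both ring A stereocentres here.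

Step 6
Reactants: 7 (3R,6R)-3-hydroxy-7,8-dihydro-α-ionone ethylene ketal
Product: 8 (3R,6R)-3-(TBSO)-7,8-dihydro-α-ionone ethylene ketal
Conditions: TBSCl, imidazole, DMF, rt
Reagents that add atoms: tert-butyldimethylsilyl chloride, CC(C)(C)[Si](C)(C)Cl
Why: Standard silylation of the secondary allylic alcohol gives an ether that tolerates the amide bases, the acetylide, the hydroiodination and the carbonylation that follow.

Step 7
Reactants: 8 (3R,6R)-3-(TBSO)-7,8-dihydro-α-ionone ethylene ketal
Product: 9 (3R,6R)-3-(TBSO)-7,8-dihydro-α-ionone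
Conditions: PPTS, acetone–H2O (10:1), 50 °C
Reagents that add atoms: water, O
Why: Mild acid-catalysed ketal hydrolysis releases the methyl ketone, and the secondary silyl ether should survive pyridinium tosylate.

Step 8
Reactants: 9 (3R,6R)-3-(TBSO)-7,8-dihydro-α-ionone
Product: 12 ring A butyne, via lithium enolate 10 (not isolated), via enol diethyl phosphate 11 (not isolated)
Conditions: LiN(i-Pr)2 (1.1 equiv), THF, −78 °C; ClP(O)(OEt)2, −78 °C → rt; LiN(i-Pr)2 (2.3 equiv), −78 °C → rt; then H2O
Reagents that add atoms: none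
Why: Kinetic deprotonation at the methyl group, O-phosphorylation and base-induced elimination of diethyl phosphate from the terminal enol phosphate (enol phosphate elimination) convert the methyl ketone into the terminal alkyne C9≡C10.

Step 9
Reactants: 13 (E)-3-methylpent-2-en-4-yn-1-ol
Product: 14 (E)-TBS ether of 3-methylpent-2-en-4-yn-1-ol
Conditions: TBSCl, imidazole, DMF, rt
Reagents that add atoms: tert-butyldimethylsilyl chloride, CC(C)(C)[Si](C)(C)Cl
Why: Standard silylation of the primary allylic alcohol, with the E trisubstituted alkene (later C13=C14) already in place.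

Step 10
Reactants: 14 (E)-TBS ether of 3-methylpent-2-en-4-yn-1-ol
Product: 16 (E)-5-(TBSO)-3-methylpent-3-enal, via dienyl(dicyclohexyl)borane 15 (not isolated)
Conditions: Cy2BH (1.05 equiv), THF, 0 °C; then H2O2, pH 7 phosphate buffer, 0 °C → rt; used at once
Reagents that add atoms: hydrogen peroxide, OO
Why: Anti-Markovnikov monohydroboration of the terminal alkyne by a hindered dialkylborane spares the trisubstituted alkene, and buffered oxidation (hydroboration–oxidation) gives a dienol whose α-protonation should deliver the β,γ-unsaturated aldehyde with the E alkene unchanged.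

Step 11
Reactants: 12 ring A butyne; 16 (E)-5-(TBSO)-3-methylpent-3-enal
Product: 18 propargylic alcohol ring A–CH2CH2–C≡C–CH(OH)–CH2–C(CH3)=CH–CH2OTBS (epimers at C11), via lithium acetylide 17 (not isolated)
Conditions: n-BuLi, THF, −78 °C; then 16, −78 °C
Reagents that add atoms: none
Why: 1,2-Addition of the lithium acetylide to the aldehyde at low temperature should outrun enolisation and forms the C10–C11 bond; the new carbinol centre is removed in step 12.

Step 12
Reactants: 18 propargylic alcohol
Product: 19 ynone ring A–CH2CH2–C≡C–C(=O)–CH2–C(CH3)=CH–CH2OTBS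
Conditions: Dess–Martin periodinane, pyridine, CH2Cl2, 0 °C → rt
Reagents that add atoms: none
Why: Dess–Martin oxidation of the propargylic alcohol under buffered, non-basic conditions should give the ynone without moving the β,γ-double bond.

Step 13
Reactants: 19 ynone
Product: 20 (Z)-β-iodoenone ring A–CH2CH2–C(I)=CH–C(=O)–CH2–C(CH3)=CH–CH2OTBS
Conditions: NaI (2 equiv), AcOH (3 equiv), MeCN, 0 °C → rt, dark
Reagents that add atoms: sodium iodide, [Na+].[I-]
Why: Conjugate hydroiodination of the ynone, in which iodide adds to C9 and the allenol is protonated at C10 anti to iodine, gives the kinetic Z isomer with iodine cis to the carbonyl group.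

Step 14
Reactants: 20 (Z)-β-iodoenone; 21 carbon monoxide
Product: 22 ring A (Z)-ylidenebutenolide with the silyloxy dienyl arm
Conditions: CO (3 atm), PdCl2(PPh3)2 (5 mol %), Et3N (2 equiv), DMF, 60 °C, dark
Reagents that add atoms: none
Why: Zerovalent palladium, formed in the flask from PdCl2(PPh3)2, inserts into the vinylic carbon–iodine bond at C9 with retention of geometry, and CO insertion gives an acylpalladium iodide whose acyl carbon C19 is held cis to the C11 ketone. Triethylamine enolises the ketone toward C12, its only sp3 α-carbon, and the dienol oxygen attacks the acyl group, which closes the lactone and returns zerovalent palladium. The closest known reaction type is the palladium-catalysed carbonylative lactonisation of (Z)-β-iodoenones to (Z)-γ-alkylidenebutenolides. Ring C closes by 5-exo-trig O-acylation, which forms the C9–C19 and C19–O bonds, and the C11=C12 bond comes from the enol. No stereocentre is formed; the step needs O- over C-acylation, CO insertion ahead of carbopalladation of the C13=C14 alkene, and Z geometry at C11=C12. The cis iodoenone geometry enforces the five-membered O-closure, CO pressure favours insertion, and the Z dienol ester, with C13 turned away from the ring hydrogen on C10, is the less strained product.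

Step 15
Reactants: 22 ring A (Z)-ylidenebutenolide with the silyloxy dienyl arm
Product: 23 butenolide dienyl alcohol (C15–OH free)
Conditions: HF·pyridine, pyridine, THF, 0 °C
Reagents that add atoms: none
Why: Buffered fluoride-mediated desilylation should remove the unhindered primary allylic silyl ether well before the secondary ring A ether, and the non-basic medium spares the enol lactone.

Step 16
Reactants: 23 butenolide dienyl alcohol
Product: 24 butenolide dienal (C15 aldehyde)
Conditions: MnO2 (activated, excess), CH2Cl2, rt, dark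
Reagents that add atoms: none
Why: Allylic oxidation with MnO2 is selective for the conjugated primary alcohol and is neutral enough for the ylidenebutenolide.

Step 17
Reactants: 25 ketoisophorone
Product: 26 (S)-phorenol, (4S)-4-hydroxy-2,6,6-trimethylcyclohex-2-en-1-one
Conditions: RuCl[(S,S)-TsDPEN](p-cymene) (0.5 mol %), KOH (1 mol %), i-PrOH, rt
Reagents that add atoms: none
Why: Noyori-type asymmetric transfer hydrogenation should reduce only the unhindered C4 carbonyl, and the (S,S)-ligand is expected to deliver the S carbinol (the later 3′R centre) through the usual CH/π model with the alkene flank in the place of an aryl group.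

Step 18
Reactants: 26 (S)-phorenol
Product: 27 (4S)-4-(TBSO)-2,6,6-trimethylcyclohex-2-en-1-one
Conditions: TBSCl, imidazole, DMF, rt
Reagents that add atoms: tert-butyldimethylsilyl chloride, CC(C)(C)[Si](C)(C)Cl
Why: Standard silylation of the secondary alcohol.

Step 19
Reactants: 27 (4S)-4-(TBSO)-2,6,6-trimethylcyclohex-2-en-1-one
Product: 29 (4R)-4-(TBSO)-2,6,6-trimethylcyclohex-1-en-1-yl triflate, via lithium enolate 28 (not isolated)
Conditions: Li[(s-Bu)3BH], THF, −78 °C; then PhNTf2, −78 °C → rt
Reagents that add atoms: N-phenylbis(trifluoromethanesulfonimide), O=S(=O)(N(c1ccccc1)S(=O)(=O)C(F)(F)F)C(F)(F)F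
Why: Conjugate reduction of the enone, whose carbonyl is shielded on both sides, gives the tetrasubstituted enolate regiospecifically, and O-triflation traps it as the enol triflate (reductive triflation); the carbinol centre is untouched and only its descriptor changes.

Step 20
Reactants: 13 (E)-3-methylpent-2-en-4-yn-1-ol
Product: 30 (2E,4E)-3-methyl-5-(tributylstannyl)penta-2,4-dien-1-ol
Conditions: Bu3SnH, PdCl2(PPh3)2 (2 mol %), THF, 0 °C; chromatography
Reagents that add atoms: tributyltin hydride, CCCC[SnH](CCCC)CCCC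
Why: Palladium-catalysed syn hydrostannation of the terminal alkyne should place tin mainly on the terminal carbon and give the E alkenylstannane, with the minor internal regioisomer removed by chromatography.

Step 21
Reactants: 29 (4R)-4-(TBSO)-2,6,6-trimethylcyclohex-1-en-1-yl triflate; 30 (2E,4E)-3-methyl-5-(tributylstannyl)penta-2,4-dien-1-ol
Product: 31 ring B C15 dienol, (2E,4E)-5-[(4R)-4-(TBSO)-2,6,6-trimethylcyclohex-1-en-1-yl]-3-methylpenta-2,4-dien-1-ol
Conditions: Pd2(dba)3 (2.5 mol %), AsPh3 (20 mol %), NMP, 60 °C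
Reagents that add atoms: none
Why: Stille coupling of the hindered enol triflate, helped by the weakly bound arsine ligand in a polar solvent, forms the C6′–C7′ bond with retention of the stannane geometry.

Step 22
Reactants: 31 ring B C15 dienol
Product: 32 ring B C15 dienal
Conditions: MnO2 (activated, excess), CH2Cl2, rt, dark
Reagents that add atoms: none
Why: Allylic oxidation with MnO2 gives the conjugated aldehyde without touching the silyl ether.

Step 23
Reactants: 32 ring B C15 dienal; 33 triethyl 3-methyl-4-phosphonocrotonate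
Product: 35 ethyl (3′R)-3′-(TBSO)-retinoate (all-E), via lithiated phosphonate 34 (not isolated)
Conditions: 33, n-BuLi, DMPU, THF, −78 °C; then 32, −78 → 0 °C
Reagents that add atoms: none
Why: Horner–Wadsworth–Emmons olefination with the stabilised C5 phosphonate anion should form the C11′=C12′ bond E-selectively, and any 13′-cis ester is removed by chromatography.

Step 24
Reactants: 35 ethyl (3′R)-3′-(TBSO)-retinoate
Product: 36 (3′R)-3′-(TBSO)-retinol (all-E)
Conditions: i-Bu2AlH (2.2 equiv), THF, −78 °C; Rochelle salt work-up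
Reagents that add atoms: none
Why: 1,2-Reduction of the conjugated ester by the aluminium hydride gives the polyenyl primary alcohol.

Step 25
Reactants: 36 (3′R)-3′-(TBSO)-retinol
Product: 37 (3′R)-3′-(TBSO)-retinyl triphenylphosphonium bromide
Conditions: PPh3·HBr, CH2Cl2, 0 °C → rt, dark
Reagents that add atoms: triphenylphosphine hydrobromide, [Br-].[PH+](c1ccccc1)(c1ccccc1)c1ccccc1
Why: Acid-promoted ionisation of the polyenyl alcohol and capture of the delocalised cation by triphenylphosphine at the terminal carbon give the all-E phosphonium salt, and the aprotic, weakly acidic medium should keep the silyl ether.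

Step 26
Reactants: 37 (3′R)-3′-(TBSO)-retinyl triphenylphosphonium bromide; 24 butenolide dienal
Product: 40 all-E bis(TBS) ether of the target, via ylide 38 (not isolated), via 15-cis isomer 39 (not isolated)
Conditions: NaN(SiMe3)2 (1.0 equiv), THF, −78 °C; then 24, −78 → 0 °C; then heptane, 90 °C, dark, argon
Reagents that add atoms: none
Why: Wittig olefination of the conjugated aldehyde with the preformed semi-stabilised ylide forms C15=C15′ as an E/Z mixture, and the central cis isomer should relax thermally to the all-E polyene without disturbing the Z ylidenebutenolide.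

Step 27
Reactants: 40 all-E bis(TBS) ether of the target
Product: 41 target, (3R,6R,3′R)-dihydroxy butenolide carotenoid
Conditions: HF·pyridine, pyridine, THF, 0 °C → rt, dark
Reagents that add atoms: none
Why: Buffered fluoride-mediated desilylation frees both secondary alcohols under non-basic conditions that the enol lactone and the polyene should tolerate.

**Compound list**

1 | (±)-α-ionone | CC(=O)/C=C/C1C(C)=CCCC1(C)C | starting material
2 | triethylsilyl enol ether of dihydro-α-ionone (racemic) | CC(O[Si](CC)(CC)CC)=CCC1C(C)=CCCC1(C)C | intermediate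
3 | (±)-7,8-dihydro-α-ionone | CC(=O)CCC1C(C)=CCCC1(C)C | intermediate
4 | (±)-2-methyl-2-[2-(2,6,6-trimethylcyclohex-2-en-1-yl)ethyl]-1,3-dioxolane | CC1(CCC2C(C)=CCCC2(C)C)OCCO1 | intermediate
5 | (±)-4-[2-(2-methyl-1,3-dioxolan-2-yl)ethyl]-3,5,5-trimethylcyclohex-2-en-1-one | CC1(CCC2C(C)=CC(=O)CC2(C)C)OCCO1 | intermediate
6 | (±)-trans-4-[2-(2-methyl-1,3-dioxolan-2-yl)ethyl]-3,5,5-trimethylcyclohex-2-en-1-ol (racemate; SMILES shows the 1R,4R enantiomer) | CC1=C[C@H](O)CC(C)(C)[C@H]1CCC2(C)OCCO2 | intermediate
7 | (1R,4R)-4-[2-(2-methyl-1,3-dioxolan-2-yl)ethyl]-3,5,5-trimethylcyclohex-2-en-1-ol (carotenoid locants 3R,6R) | CC1=C[C@H](O)CC(C)(C)[C@H]1CCC2(C)OCCO2 | intermediate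
8 | TBS ether of 7 | CC1=C[C@H](O[Si](C)(C)C(C)(C)C)CC(C)(C)[C@H]1CCC2(C)OCCO2 | intermediate
9 | 4-[(1R,4R)-4-(TBSO)-2,6,6-trimethylcyclohex-2-en-1-yl]butan-2-one | CC1=C[C@H](O[Si](C)(C)C(C)(C)C)CC(C)(C)[C@H]1CCC(C)=O | intermediate
10 | terminal lithium enolate of 9 | CC1=C[C@H](O[Si](C)(C)C(C)(C)C)CC(C)(C)[C@H]1CCC(=C)O[Li] | intermediate
11 | terminal enol diethyl phosphate of 9 | CC1=C[C@H](O[Si](C)(C)C(C)(C)C)CC(C)(C)[C@H]1CCC(=C)OP(=O)(OCC)OCC | intermediate
12 | ring A butyne, tert-butyl{[(1R,4R)-4-(but-3-yn-1-yl)-3,5,5-trimethylcyclohex-2-en-1-yl]oxy}dimethylsilane | CC1=C[C@H](O[Si](C)(C)C(C)(C)C)CC(C)(C)[C@H]1CCC#C | intermediate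
13 | (E)-3-methylpent-2-en-4-yn-1-ol | C#C/C(C)=C/CO | starting material
14 | (E)-tert-butyldimethyl[(3-methylpent-2-en-4-yn-1-yl)oxy]silane | C#C/C(C)=C/CO[Si](C)(C)C(C)(C)C | intermediate
15 | (1E,3E)-[5-(TBSO)-3-methylpenta-1,3-dien-1-yl]dicyclohexylborane | C1CCCCC1B(/C=C/C(C)=C/CO[Si](C)(C)C(C)(C)C)C1CCCCC1 | intermediate
16 | (E)-5-(TBSO)-3-methylpent-3-enal | O=CC/C(C)=C/CO[Si](C)(C)C(C)(C)C | intermediate
17 | lithium acetylide of 12 | CC1=C[C@H](O[Si](C)(C)C(C)(C)C)CC(C)(C)[C@H]1CCC#C[Li] | intermediate
18 | propargylic alcohol, ring A–CH2CH2–C≡C–CH(OH)–CH2–C(CH3)=CH–CH2OTBS (E alkene; epimers at the carbinol carbon) | CC1=C[C@H](O[Si](C)(C)C(C)(C)C)CC(C)(C)[C@H]1CCC#CC(O)C/C(C)=C/CO[Si](C)(C)C(C)(C)C | intermediate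
19 | ynone, ring A–CH2CH2–C≡C–C(=O)–CH2–C(CH3)=CH–CH2OTBS | CC1=C[C@H](O[Si](C)(C)C(C)(C)C)CC(C)(C)[C@H]1CCC#CC(=O)C/C(C)=C/CO[Si](C)(C)C(C)(C)C | intermediate
20 | (Z)-β-iodoenone, ring A–CH2CH2–C(I)=CH–C(=O)–CH2–C(CH3)=CH–CH2OTBS | CC1=C[C@H](O[Si](C)(C)C(C)(C)C)CC(C)(C)[C@H]1CC/C(I)=C/C(=O)C/C(C)=C/CO[Si](C)(C)C(C)(C)C | intermediate
21 | carbon monoxide | [C-]#[O+] | starting material
22 | ring A (Z)-ylidenebutenolide with the (E)-silyloxy dienyl arm | CC1=C[C@H](O[Si](C)(C)C(C)(C)C)CC(C)(C)[C@H]1CCC1=C/C(=C/C(C)=C/CO[Si](C)(C)C(C)(C)C)OC1=O | intermediate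
23 | butenolide dienyl alcohol (C15–OH) | CC1=C[C@H](O[Si](C)(C)C(C)(C)C)CC(C)(C)[C@H]1CCC1=C/C(=C/C(C)=C/CO)OC1=O | intermediate
24 | butenolide dienal (C15 aldehyde) | CC1=C[C@H](O[Si](C)(C)C(C)(C)C)CC(C)(C)[C@H]1CCC1=C/C(=C/C(C)=C/C=O)OC1=O | intermediate
25 | ketoisophorone, 2,6,6-trimethylcyclohex-2-ene-1,4-dione | CC1=CC(=O)CC(C)(C)C1=O | starting material
26 | (4S)-4-hydroxy-2,6,6-trimethylcyclohex-2-en-1-one | CC1=C[C@@H](O)CC(C)(C)C1=O | intermediate
27 | (4S)-4-(TBSO)-2,6,6-trimethylcyclohex-2-en-1-one | CC1=C[C@@H](O[Si](C)(C)C(C)(C)C)CC(C)(C)C1=O | intermediate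
28 | lithium (4R)-4-(TBSO)-2,6,6-trimethylcyclohex-1-en-1-olate | [Li]OC1=C(C)C[C@@H](O[Si](C)(C)C(C)(C)C)CC1(C)C | intermediate
29 | (4R)-4-(TBSO)-2,6,6-trimethylcyclohex-1-en-1-yl trifluoromethanesulfonate | FC(F)(F)S(=O)(=O)OC1=C(C)C[C@@H](O[Si](C)(C)C(C)(C)C)CC1(C)C | intermediate
30 | (2E,4E)-3-methyl-5-(tributylstannyl)penta-2,4-dien-1-ol | CCCC[Sn](CCCC)(CCCC)/C=C/C(C)=C/CO | intermediate
31 | (2E,4E)-5-[(4R)-4-(TBSO)-2,6,6-trimethylcyclohex-1-en-1-yl]-3-methylpenta-2,4-dien-1-ol | OC/C=C(C)/C=C/C1=C(C)C[C@@H](O[Si](C)(C)C(C)(C)C)CC1(C)C | intermediate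
32 | (2E,4E)-5-[(4R)-4-(TBSO)-2,6,6-trimethylcyclohex-1-en-1-yl]-3-methylpenta-2,4-dienal | O=C/C=C(C)/C=C/C1=C(C)C[C@@H](O[Si](C)(C)C(C)(C)C)CC1(C)C | intermediate
33 | triethyl 3-methyl-4-phosphonocrotonate (commercial E/Z mixture; E isomer shown) | CCOC(=O)/C=C(\C)CP(=O)(OCC)OCC | starting material
34 | lithiated phosphonate from 33 | CCOC(=O)/C=C(\C)C([Li])P(=O)(OCC)OCC | intermediate
35 | ethyl (3′R)-3′-(TBSO)-retinoate (all-E) | CCOC(=O)/C=C(C)/C=C/C=C(C)/C=C/C1=C(C)C[C@@H](O[Si](C)(C)C(C)(C)C)CC1(C)C | intermediate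
36 | (3′R)-3′-(TBSO)-retinol (all-E) | OC/C=C(C)/C=C/C=C(C)/C=C/C1=C(C)C[C@@H](O[Si](C)(C)C(C)(C)C)CC1(C)C | intermediate
37 | (3′R)-3′-(TBSO)-retinyl triphenylphosphonium bromide (all-E) | [Br-].C(/C=C(C)/C=C/C=C(C)/C=C/C1=C(C)C[C@@H](O[Si](C)(C)C(C)(C)C)CC1(C)C)[P+](c1ccccc1)(c1ccccc1)c1ccccc1 | intermediate
38 | ylide from 37 | C(/C=C(C)/C=C/C=C(C)/C=C/C1=C(C)C[C@@H](O[Si](C)(C)C(C)(C)C)CC1(C)C)=P(c1ccccc1)(c1ccccc1)c1ccccc1 | intermediate
39 | 15-cis isomer of 40 | CC1=C[C@H](O[Si](C)(C)C(C)(C)C)CC(C)(C)[C@H]1CCC1=C/C(=C/C(C)=C/C=C\C=C(C)\C=C\C=C(C)\C=C\C2=C(C)C[C@@H](O[Si](C)(C)C(C)(C)C)CC2(C)C)OC1=O | intermediate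
40 | all-E bis(TBS) ether of the target | CC1=C[C@H](O[Si](C)(C)C(C)(C)C)CC(C)(C)[C@H]1CCC1=C/C(=C/C(C)=C/C=C/C=C(C)/C=C/C=C(C)/C=C/C2=C(C)C[C@@H](O[Si](C)(C)C(C)(C)C)CC2(C)C)OC1=O | intermediate
41 | target, (3R,6R,3′R)-dihydroxy 7,8-dihydro butenolide carotenoid (C11=C12 Z, all other chain double bonds E) | CC1=C[C@H](O)CC(C)(C)[C@H]1CCC1=C/C(=C/C(C)=C/C=C/C=C(C)/C=C/C=C(C)/C=C/C2=C(C)C[C@@H](O)CC2(C)C)OC1=O | target

**Step count**

Total: 27 steps. Longest linear sequence: 16 steps (steps 1–8, 11–16, 26 and 27).

**Steps most likely to fail**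

1. Step 14 (carbonylative lactonisation). Capture of the acylpalladium by the enol oxygen may be slower than base-induced migration of the C13=C14 bond, carbopalladation of that alkene or protodeiodination, and the vinyl iodide may lose its Z geometry before insertion. The fallback uses CO2 as the carbonyl source and closes the ring by lactonisation of a hydroxy acid; it sets out from 20 and comes back at 22. Luche reduction of 20 (NaBH4, CeCl3·7H2O, MeOH, −40 °C) should give the (Z)-γ-iodo allylic alcohol F1. Deprotonation and iodine–lithium exchange (n-BuLi, then t-BuLi, THF, −78 °C), carboxylation with CO2 and acidic work-up should close the γ-substituted butenolide F2. Enolisation and silylation (i-Pr3SiOTf, Et3N, CH2Cl2, 0 °C) give the 2-silyloxyfuran F3, and bromination at C11 (NBS, THF, −78 °C) gives the 5-bromobutenolide F4. Dehydrobromination toward C12 (Et3N, 0 °C) then restores the conjugated (Z)-ylidenebutenolide 22.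

2. Step 26 (Wittig reaction). The ylide or residual base may attack the enol lactone, the central double bond may form with poor E selectivity, and the thermal equilibration may be incomplete or may erode the butenolide. The fallback is a Julia–Kocienski olefination with the polarity reversed; it sets out from 23 and 36 and comes back at 40. Mitsunobu thioetherification of 23 (2-mercaptobenzothiazole, PPh3, DIAD, THF, 0 °C) gives the benzothiazolyl sulfide F5, which is oxidised at sulfur ((NH4)6Mo7O24 (cat.), H2O2, EtOH, 0 °C) to the benzothiazolyl sulfone F6. MnO2 oxidation of 36 gives the silylated (3′R)-3′-hydroxyretinal F7. Deprotonation of F6 (NaN(SiMe3)2, THF, −78 °C) in the presence of F7 forms the C15=C15′ bond with loss of SO2 and benzothiazolone, and the same thermal equilibration leads to 40.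

3. Step 10 (hydroboration–oxidation). The β,γ-double bond may slip into conjugation with the aldehyde during the oxidative work-up, and a second hydroboration of the alkenylborane may lower the conversion. The fallback makes the aldehyde by oxidation of a homoallylic alcohol under non-basic conditions; it sets out from 14 and comes back at 16. Semihydrogenation of 14 (H2, Pd/CaCO3 poisoned with Pb(OAc)2, quinoline, hexane) gives the silyl-protected (E)-3-methylpenta-2,4-dien-1-ol F8. Hydroboration of its terminal vinyl group with 9-BBN-H and oxidation (NaOH, H2O2) give the homoallylic alcohol F9, and Dess–Martin oxidation (pyridine, CH2Cl2, 0 °C) gives 16 for immediate use.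

**Further compounds**

F1 | step 14 | (Z)-γ-iodo allylic alcohol from 20 (epimers at the carbinol carbon) | CC1=C[C@H](O[Si](C)(C)C(C)(C)C)CC(C)(C)[C@H]1CC/C(I)=C/C(O)C/C(C)=C/CO[Si](C)(C)C(C)(C)C
F2 | step 14 | γ-substituted butenolide (epimers at C11) | CC1=C[C@H](O[Si](C)(C)C(C)(C)C)CC(C)(C)[C@H]1CCC1=CC(C/C(C)=C/CO[Si](C)(C)C(C)(C)C)OC1=O
F3 | step 14 | 2-(triisopropylsilyloxy)furan | CC1=C[C@H](O[Si](C)(C)C(C)(C)C)CC(C)(C)[C@H]1CCc1cc(C/C(C)=C/CO[Si](C)(C)C(C)(C)C)oc1O[Si](C(C)C)(C(C)C)C(C)C
F4 | step 14 | 5-bromobutenolide (epimers at C11) | CC1=C[C@H](O[Si](C)(C)C(C)(C)C)CC(C)(C)[C@H]1CCC1=CC(Br)(C/C(C)=C/CO[Si](C)(C)C(C)(C)C)OC1=O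
F5 | step 26 | benzothiazolyl sulfide of the butenolide dienyl arm | CC1=C[C@H](O[Si](C)(C)C(C)(C)C)CC(C)(C)[C@H]1CCC1=C/C(=C/C(C)=C/CSc2nc3ccccc3s2)OC1=O
F6 | step 26 | benzothiazolyl sulfone of the butenolide dienyl arm | CC1=C[C@H](O[Si](C)(C)C(C)(C)C)CC(C)(C)[C@H]1CCC1=C/C(=C/C(C)=C/CS(=O)(=O)c2nc3ccccc3s2)OC1=O
F7 | step 26 | (3′R)-3′-(TBSO)-retinal (all-E) | O=C/C=C(C)/C=C/C=C(C)/C=C/C1=C(C)C[C@@H](O[Si](C)(C)C(C)(C)C)CC1(C)C
F8 | step 10 | (E)-tert-butyldimethyl[(3-methylpenta-2,4-dien-1-yl)oxy]silane | C=C/C(C)=C/CO[Si](C)(C)C(C)(C)C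
F9 | step 10 | (E)-5-(TBSO)-3-methylpent-3-en-1-ol | OCC/C(C)=C/CO[Si](C)(C)C(C)(C)C
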